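**Strategy.** The route rests on disconnecting the C2–C3 bond of the 2,3-dihydro-1,4-benzodioxine ring. C2, the benzylic CH between a ring oxygen and the guaiacyl ring, is a latent acetal carbon; C3, the CH(CH2OH) on the other ring oxygen, a latent α-aryloxy ester carbon. A 2-aryl-1,3-benzodioxole (catechol acetal) is therefore expanded by one carbon with tert-butyl diazoacetate: a chiral copper carbene forms an oxonium ylide at the acetal oxygen meta to the benzoate ester, and a formal [1,2]-shift gives the trans-diester, both stereocentres and the C2–C3 bond in one operation. Ester reduction, chalcone formation, Algar–Flynn–Oyamada oxidation and hydrogenolysis then build the trihydroxyflavonol.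

Key step: step 2

Assumption 1: the sense of induction of the copper/bis(oxazoline) catalyst in step 2 cannot be predicted with confidence; both antipodes of the ligand are commercial, and the one that gives the (2R,3S)-ester is meant.
Assumption 2: acetophenone 11 is taken as a commercial flavonoid building block.

**Step 1**
Reactants: 1 methyl 3,4-dihydroxybenzoate; 2 O-benzylvanillin (4-(benzyloxy)-3-methoxybenzaldehyde)
Product: 4 methyl 2-[4-(benzyloxy)-3-methoxyphenyl]-1,3-benzodioxole-5-carboxylate (racemic), via dimethyl acetal 3 (not isolated)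
Conditions: 2, HC(OMe)3, CSA (cat.), MeOH, 50 °C; evaporate; then 1, CSA (cat.), toluene, 110 °C, MeOH distilled off; Et3N quench
Reagents that add atoms: none
Why: Acid-catalysed transacetalisation, in which the p-alkoxybenzyl oxocarbenium ion from 3 is captured by both catechol oxygens of 1 and removal of methanol drives the equilibrium; the acetal centre forms racemic and is erased again in step 2.

**Step 2**
Reactants: 4 methyl 2-[4-(benzyloxy)-3-methoxyphenyl]-1,3-benzodioxole-5-carboxylate; 5 tert-butyl diazoacetate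
Product: 8 diester 3-tert-butyl 6-methyl (2R,3S)-2-[4-(benzyloxy)-3-methoxyphenyl]-2,3-dihydro-1,4-benzodioxine-3,6-dicarboxylate, via oxonium ylide 6 (not isolated), via oxocarbenium enolate 7 (not isolated)
Conditions: Cu(MeCN)4PF6 (5 mol%), tBu-box [2,2'-(propane-2,2-diyl)bis(4-tert-butyl-4,5-dihydrooxazole), 6 mol%; ligand antipode chosen for (2R,3S)-8], CH2Cl2, 25 °C, 5 (2.5 equiv) added slowly by syringe pump
Reagents that add atoms: none
Why: Proposed new method: the monovalent copper carbene from 5 should be captured by the more electron-rich acetal oxygen of 4 (meta to CO2Me; the para oxygen is deactivated by conjugation with the ester) to give ylide 6, whose O–C(acetal) bond ionises to the oxocarbenium/copper enolate 7, stabilised by the remaining ring oxygen and the p-benzyloxyaryl group, and 7 recloses by C–C bond formation, so that the carbene carbon is inserted into the acetal C–O bond and the five-membered 1,3-dioxole becomes the six-membered 1,4-dioxane (formal [1,2]-Stevens shift). The closest known reaction types are the metal-carbene ring expansion of 2-aryl-1,3-dioxolanes to 1,4-dioxanes through oxonium ylides and the copper/chiral-ligand enantioselective ring expansion of oxetanes to tetrahydrofurans with diazoacetates; neither has been shown on catechol acetals, whose aryl-bound oxygens are weaker donors. The ring closes in a 6-(enolexo)-endo-trig mode, the enolate carbon attacking the oxocarbenium carbon. C3 is expected to be set by the bis(oxazoline)-copper-bound enolate, which exposes one face of the enolate carbon, and C2 by a chair-like closure that places aryl and ester pseudo-equatorial (trans); the racemic acetal centre of 4 is erased in 7, so both enantiomers of 4 should converge. The step needs ylide formation to win over arene cyclopropanation and carbene dimerisation (copper instead of rhodium, slow addition of 5), attack at the correct acetal oxygen (secured by the para ester), and fast heterolysis compared with the unproductive ylides at the OMe and OBn oxygens, which can only revert.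

**Step 3**
Reactants: 8 diester 3-tert-butyl 6-methyl (2R,3S)-2-[4-(benzyloxy)-3-methoxyphenyl]-2,3-dihydro-1,4-benzodioxine-3,6-dicarboxylate
Product: 9 diol [(2R,3R)-2-[4-(benzyloxy)-3-methoxyphenyl]-2,3-dihydro-1,4-benzodioxine-3,6-diyl]dimethanol
Conditions: LiAlH4, THF, 0 °C to 25 °C; Fieser work-up
Reagents that add atoms: none
Why: Hydride reduction of both esters by LiAlH4 should give the benzylic and the primary alcohol without touching either ring stereocentre (the C3 descriptor changes from S to R only through the CIP priorities).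

**Step 4**
Reactants: 9 diol [(2R,3R)-2-[4-(benzyloxy)-3-methoxyphenyl]-2,3-dihydro-1,4-benzodioxine-3,6-diyl]dimethanol
Product: 10 hydroxy aldehyde (2R,3R)-2-[4-(benzyloxy)-3-methoxyphenyl]-3-(hydroxymethyl)-2,3-dihydro-1,4-benzodioxine-6-carbaldehyde
Conditions: MnO2 (activated, excess), CH2Cl2, 25 °C
Reagents that add atoms: none
Why: Chemoselective MnO2 oxidation, in which only the benzylic alcohol is activated, so the aliphatic primary alcohol and the benzyl ether should survive.

**Step 5**
Reactants: 10 hydroxy aldehyde (2R,3R)-2-[4-(benzyloxy)-3-methoxyphenyl]-3-(hydroxymethyl)-2,3-dihydro-1,4-benzodioxine-6-carbaldehyde; 11 acetophenone 1-[2,4-bis(benzyloxy)-6-hydroxyphenyl]ethan-1-one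
Product: 12 chalcone (E)-1-[2,4-bis(benzyloxy)-6-hydroxyphenyl]-3-[(2R,3R)-2-[4-(benzyloxy)-3-methoxyphenyl]-3-(hydroxymethyl)-2,3-dihydro-1,4-benzodioxin-6-yl]prop-2-en-1-one
Conditions: KOH (50% aq.), EtOH/THF, 25 °C
Reagents that add atoms: none
Why: Claisen–Schmidt aldol condensation of the enolate of 11 with the non-enolisable aldehyde 10, followed by E1cB dehydration to the thermodynamically favoured (E)-enone; the benzodioxane has no acidic C–H and should be inert.

**Step 6**
Reactants: 12 chalcone (E)-1-[2,4-bis(benzyloxy)-6-hydroxyphenyl]-3-[(2R,3R)-2-[4-(benzyloxy)-3-methoxyphenyl]-3-(hydroxymethyl)-2,3-dihydro-1,4-benzodioxin-6-yl]prop-2-en-1-one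
Product: 14 tribenzyl flavonol 5,7-bis(benzyloxy)-2-[(2R,3R)-2-[4-(benzyloxy)-3-methoxyphenyl]-3-(hydroxymethyl)-2,3-dihydro-1,4-benzodioxin-6-yl]-3-hydroxy-4H-chromen-4-one, via dihydroflavonol 13 (not isolated)
Conditions: H2O2 (30% aq.), NaOH (aq.), MeOH/THF, 0 °C to 25 °C
Reagents that add atoms: hydrogen peroxide OO
Why: Algar–Flynn–Oyamada reaction, in which alkaline hydroperoxide effects oxidative cyclisation of the 2'-hydroxychalcone to the 3-hydroxyflavanone 13, which is dehydrogenated in the same medium to the flavonol while the remote benzodioxane stereocentres are untouched.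

**Step 7**
Reactants: 14 tribenzyl flavonol 5,7-bis(benzyloxy)-2-[(2R,3R)-2-[4-(benzyloxy)-3-methoxyphenyl]-3-(hydroxymethyl)-2,3-dihydro-1,4-benzodioxin-6-yl]-3-hydroxy-4H-chromen-4-one
Product: 15 target 2-[(2R,3R)-2-(4-hydroxy-3-methoxyphenyl)-3-(hydroxymethyl)-2,3-dihydro-1,4-benzodioxin-6-yl]-3,5,7-trihydroxy-4H-chromen-4-one
Conditions: H2 (1 atm), Pd/C (10 wt% palladium on carbon), THF/MeOH, 25 °C
Reagents that add atoms: none
Why: Catalytic hydrogenolysis should cleave the three primary benzyl aryl ethers faster than the hindered secondary cyclic benzylic C–O bond of the benzodioxane and leave the flavonol enone intact.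

**Compound list**
1 | methyl 3,4-dihydroxybenzoate | COC(=O)c1ccc(O)c(O)c1 | starting material
2 | 4-(benzyloxy)-3-methoxybenzaldehyde (O-benzylvanillin) | COc1cc(C=O)ccc1OCc1ccccc1 | starting material
3 | 1-(benzyloxy)-4-(dimethoxymethyl)-2-methoxybenzene (dimethyl acetal of 2) | COC(OC)c1ccc(OCc2ccccc2)c(OC)c1 | intermediate (not isolated)
4 | methyl 2-[4-(benzyloxy)-3-methoxyphenyl]-1,3-benzodioxole-5-carboxylate (racemic acetal) | COC(=O)c1ccc2OC(c3ccc(OCc4ccccc4)c(OC)c3)Oc2c1 | intermediate
5 | tert-butyl diazoacetate | CC(C)(C)OC(=O)C=[N+]=[N-] | starting material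
6 | oxonium ylide at the acetal oxygen meta to the ester (drawn without copper) | COC(=O)c1ccc2OC(c3ccc(OCc4ccccc4)c(OC)c3)[O+]([CH-]C(=O)OC(C)(C)C)c2c1 | intermediate (not isolated)
7 | ring-opened oxocarbenium / ester enolate zwitterion (drawn without copper) | COC(=O)c1ccc([O+]=Cc2ccc(OCc3ccccc3)c(OC)c2)c(OC=C([O-])OC(C)(C)C)c1 | intermediate (not isolated)
8 | 3-tert-butyl 6-methyl (2R,3S)-2-[4-(benzyloxy)-3-methoxyphenyl]-2,3-dihydro-1,4-benzodioxine-3,6-dicarboxylate (trans) | COc1cc([C@H]2Oc3ccc(C(=O)OC)cc3O[C@@H]2C(=O)OC(C)(C)C)ccc1OCc1ccccc1 | intermediate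
9 | [(2R,3R)-2-[4-(benzyloxy)-3-methoxyphenyl]-2,3-dihydro-1,4-benzodioxine-3,6-diyl]dimethanol | COc1cc([C@H]2Oc3ccc(CO)cc3O[C@@H]2CO)ccc1OCc1ccccc1 | intermediate
10 | (2R,3R)-2-[4-(benzyloxy)-3-methoxyphenyl]-3-(hydroxymethyl)-2,3-dihydro-1,4-benzodioxine-6-carbaldehyde | COc1cc([C@H]2Oc3ccc(C=O)cc3O[C@@H]2CO)ccc1OCc1ccccc1 | intermediate
11 | 1-[2,4-bis(benzyloxy)-6-hydroxyphenyl]ethan-1-one | CC(=O)c1c(O)cc(OCc2ccccc2)cc1OCc1ccccc1 | starting material
12 | (E)-chalcone from 10 and 11 | COc1cc([C@H]2Oc3ccc(/C=C/C(=O)c4c(O)cc(OCc5ccccc5)cc4OCc4ccccc4)cc3O[C@@H]2CO)ccc1OCc1ccccc1 | intermediate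
13 | 5,7-bis(benzyloxy)-3-hydroxyflavanone carrying the (2R,3R)-benzodioxane (ring C centres formed as a mixture, not specified) | COc1cc([C@H]2Oc3ccc(C4Oc5cc(OCc6ccccc6)cc(OCc6ccccc6)c5C(=O)C4O)cc3O[C@@H]2CO)ccc1OCc1ccccc1 | intermediate (not isolated)
14 | 5,7-bis(benzyloxy)-2-[(2R,3R)-2-[4-(benzyloxy)-3-methoxyphenyl]-3-(hydroxymethyl)-2,3-dihydro-1,4-benzodioxin-6-yl]-3-hydroxy-4H-chromen-4-one | COc1cc([C@H]2Oc3ccc(-c4oc5cc(OCc6ccccc6)cc(OCc6ccccc6)c5c(=O)c4O)cc3O[C@@H]2CO)ccc1OCc1ccccc1 | intermediate
15 | 2-[(2R,3R)-2-(4-hydroxy-3-methoxyphenyl)-3-(hydroxymethyl)-2,3-dihydro-1,4-benzodioxin-6-yl]-3,5,7-trihydroxy-4H-chromen-4-one | COc1cc([C@H]2Oc3ccc(-c4oc5cc(O)cc(O)c5c(=O)c4O)cc3O[C@@H]2CO)ccc1O | target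

**Step count.** Total: 7 steps. Longest linear sequence: 7 steps (1 → 4 → 8 → 9 → 10 → 12 → 14 → 15).

**Steps most likely to fail**

Step 2 (key step, proposed new method). The carbene may be consumed by dimerisation or by cyclopropanation of the electron-rich arenes, because the aryl-bound acetal oxygens are poor donors. The ion pair may also collapse without regiochemical or facial control. The fallback uses known chemistry and closes the ring by two stereospecific etherifications; it sets out from 2, with 1 as the phenol partner, and comes back to the route at 9. Horner–Wadsworth–Emmons olefination of 2 (triethyl phosphonoacetate, NaH, THF) would give ethyl (E)-3-[4-(benzyloxy)-3-methoxyphenyl]acrylate F1. Reduction with iBu2AlH (CH2Cl2, −78 °C) would give (E)-3-[4-(benzyloxy)-3-methoxyphenyl]prop-2-en-1-ol F2. Sharpless asymmetric epoxidation (Ti(OiPr)4, L-(+)-diisopropyl tartrate, tBuOOH, 4 Å MS, CH2Cl2, −20 °C) would give [(2S,3S)-3-[4-(benzyloxy)-3-methoxyphenyl]oxiran-2-yl]methanol F3. The more acidic 4-phenoxide of 1 (Cs2CO3, DMF) should open the epoxide at the benzylic carbon with inversion to give methyl 4-{[(1R,2S)-1-[4-(benzyloxy)-3-methoxyphenyl]-2,3-dihydroxypropyl]oxy}-3-hydroxybenzoate F4. Selective primary silylation (TBSCl, imidazole, DMF) would give the silyl ether F5. Intramolecular Mitsunobu etherification (PPh3, DIAD, THF) with inversion at the secondary carbinol should close the trans ring to methyl (2R,3R)-2-[4-(benzyloxy)-3-methoxyphenyl]-3-{[(tert-butyldimethylsilyl)oxy]methyl}-2,3-dihydro-1,4-benzodioxine-6-carboxylate F6. Bu4NF (THF) would give methyl (2R,3R)-2-[4-(benzyloxy)-3-methoxyphenyl]-3-(hydroxymethyl)-2,3-dihydro-1,4-benzodioxine-6-carboxylate F7, and LiAlH4 reduction returns to diol 9.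

Step 6. The chalcone may cyclise through the five-membered mode to an aurone, a known tendency of 6'-alkoxy-2'-hydroxychalcones, or the electron-rich rings may be over-oxidised by alkaline peroxide. The fallback sets out from 12 and comes back at 14. Oxidative cyclisation with I2 (cat.) in DMSO at 120 °C would give the flavone 5,7-bis(benzyloxy)-2-[(2R,3R)-2-[4-(benzyloxy)-3-methoxyphenyl]-3-(hydroxymethyl)-2,3-dihydro-1,4-benzodioxin-6-yl]-4H-chromen-4-one F8. Epoxidation of its C2=C3 bond with dimethyldioxirane (acetone/CH2Cl2, 0 °C) and opening with p-TsOH (cat.) should then give flavonol 14.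

Step 1. Acetal exchange with the ester-deactivated catechol may stay incomplete. The stabilised benzylic cation may also C-alkylate the arene, or the labile acetal may hydrolyse on work-up. The fallback sets out from 2 and comes back at 4. Deoxydichlorination of 2 (oxalyl chloride, Ph3PO cat., CHCl3) would give 1-(benzyloxy)-4-(dichloromethyl)-2-methoxybenzene F9, used crude. Double O-alkylation of 1 (K2CO3, MeCN, 60 °C) should then form 4 irreversibly and without acid.

**Further compounds**
F1 | step 2 | ethyl (E)-3-[4-(benzyloxy)-3-methoxyphenyl]acrylate | CCOC(=O)/C=C/c1ccc(OCc2ccccc2)c(OC)c1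
F2 | step 2 | (E)-3-[4-(benzyloxy)-3-methoxyphenyl]prop-2-en-1-ol | OC/C=C/c1ccc(OCc2ccccc2)c(OC)c1
F3 | step 2 | [(2S,3S)-3-[4-(benzyloxy)-3-methoxyphenyl]oxiran-2-yl]methanol | OC[C@@H]1O[C@H]1c1ccc(OCc2ccccc2)c(OC)c1
F4 | step 2 | methyl 4-{[(1R,2S)-1-[4-(benzyloxy)-3-methoxyphenyl]-2,3-dihydroxypropyl]oxy}-3-hydroxybenzoate | COC(=O)c1ccc(O[C@@H]([C@@H](O)CO)c2ccc(OCc3ccccc3)c(OC)c2)c(O)c1
F5 | step 2 | methyl 4-{[(1R,2S)-1-[4-(benzyloxy)-3-methoxyphenyl]-3-[(tert-butyldimethylsilyl)oxy]-2-hydroxypropyl]oxy}-3-hydroxybenzoate | COC(=O)c1ccc(O[C@@H]([C@@H](O)CO[Si](C)(C)C(C)(C)C)c2ccc(OCc3ccccc3)c(OC)c2)c(O)c1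
F6 | step 2 | methyl (2R,3R)-2-[4-(benzyloxy)-3-methoxyphenyl]-3-{[(tert-butyldimethylsilyl)oxy]methyl}-2,3-dihydro-1,4-benzodioxine-6-carboxylate | COc1cc([C@H]2Oc3ccc(C(=O)OC)cc3O[C@@H]2CO[Si](C)(C)C(C)(C)C)ccc1OCc1ccccc1
F7 | step 2 | methyl (2R,3R)-2-[4-(benzyloxy)-3-methoxyphenyl]-3-(hydroxymethyl)-2,3-dihydro-1,4-benzodioxine-6-carboxylate | COc1cc([C@H]2Oc3ccc(C(=O)OC)cc3O[C@@H]2CO)ccc1OCc1ccccc1
F8 | step 6 | 5,7-bis(benzyloxy)-2-[(2R,3R)-2-[4-(benzyloxy)-3-methoxyphenyl]-3-(hydroxymethyl)-2,3-dihydro-1,4-benzodioxin-6-yl]-4H-chromen-4-one | COc1cc([C@H]2Oc3ccc(-c4cc(=O)c5c(OCc6ccccc6)cc(OCc6ccccc6)cc5o4)cc3O[C@@H]2CO)ccc1OCc1ccccc1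
F9 | step 1 | 1-(benzyloxy)-4-(dichloromethyl)-2-methoxybenzene | ClC(Cl)c1ccc(OCc2ccccc2)c(OC)c1
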